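## Retrosynthetic overview

1. The target is a 2,4-disubstituted 1,3-thiazole with one stereocentre, the R carbinol carbon next to CMe2. The last step is a Z-selective semireduction of a conjugated enyne to the (Z)-diene, and this alkyne is the only change of oxidation level carried through the fragment union.
2. The key disconnection is thiazole C2–CMe2. The whole left half (as its 2-benzenesulfonylthiazole) and the whole right half (as an R-configured 2,2-dimethyl-3-alkyloxirane) are joined by Cp2TiCl2-catalysed reductive epoxide opening with homolytic ipso-substitution. This step builds the quaternary carbon, unveils the free carbinol and needs no protecting group.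
3. Enabling features: C2 of the thiazole ring lies between S1 and N3. Its C–H is therefore the most acidic one (the sulfone goes on there), it is the most electron-poor ring carbon, it has no substituted ring neighbour, and both heteroatoms stabilise its radical adduct. The CMe2–CH(OH) pair maps onto a trisubstituted oxirane in which only cleavage of the O–CMe2 bond gives a tertiary radical.
4. Right half: Sonogashira coupling of an epoxy alkyne (prenyl bromide plus ethynyl Grignard reagent, then Shi epoxidation) with methyl (3-bromobut-3-enyl)carbamate (Mitsunobu amination). Left half: hydrozirconation of pent-1-en-4-yne, coupling with 4-(chloromethyl)thiazole, then C2 lithiation and sulfonylation.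
5. Rings: the thiazole ring is bought. The only ring formed is the temporary oxirane (step 4), which is opened again in step 8.

Key step: step 8

Assumption: 4-(chloromethyl)-1,3-thiazole is bought as its hydrochloride and freed with aqueous NaHCO3 just before use, and the Zn(Cu/Ag) couple of the last step is prepared and washed beforehand; neither operation is counted as a step.

## Route

Step 1
Reactants: 1 pent-1-en-4-yne; 2 4-(chloromethyl)-1,3-thiazole
Product: 4 4-[(2E)-hexa-2,5-dien-1-yl]-1,3-thiazole, via alkenylzirconocene chloride 3 (not isolated)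
Conditions: Cp2Zr(H)Cl (1.05 equiv), THF, 0 °C to rt; then 2, Pd(PPh3)4 (5 mol %), ZnCl2 (20 mol %), THF, rt to 40 °C
Reagents that add atoms: none
Why: Hydrozirconation is faster at the terminal alkyne than at the terminal alkene and adds H and Zr syn with Zr at the terminus, and the Negishi-type palladium-catalysed coupling of the E-alkenyl metal with the benzylic-type chloride keeps the E geometry.

Step 2
Reactants: 4 4-[(2E)-hexa-2,5-dien-1-yl]-1,3-thiazole
Product: 6 2-(benzenesulfonyl)-4-[(2E)-hexa-2,5-dien-1-yl]-1,3-thiazole, via 2-lithiothiazole 5 (not isolated)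
Conditions: n-BuLi (1.05 equiv), THF, −78 °C; then PhSO2F (1.1 equiv), −78 to −20 °C
Reagents that add atoms: benzenesulfonyl fluoride, O=S(=O)(F)c1ccccc1
Why: The C2–H between S1 and N3 is the most acidic C–H of 4, so azole C2 lithiation followed by sulfonylation of the heteroaryllithium with a sulfonyl fluoride places the radical nucleofuge on exactly the carbon that is to be substituted.

Step 3
Reactants: 7 1-bromo-3-methylbut-2-ene (prenyl bromide); 8 ethynylmagnesium bromide
Product: 9 5-methylhex-4-en-1-yne
Conditions: 8 (1.3 equiv, 0.5 M in THF), CuCl (5 mol %), THF, 0 °C to rt; distillation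
Reagents that add atoms: none
Why: The copper-catalysed allyl–alkynyl coupling of an alkynyl Grignard reagent takes place at the unhindered primary terminus of the prenyl halide (SN2 mode) and should give the skipped enyne.

Step 4
Reactants: 9 5-methylhex-4-en-1-yne
Product: 10 (3R)-2,2-dimethyl-3-(prop-2-yn-1-yl)oxirane
Conditions: D-fructose-derived Shi ketone (30 mol %), Oxone (2KHSO5·KHSO4·K2SO4), K2CO3, Bu4NHSO4 (cat), MeCN–dimethoxymethane / aqueous Na2B4O7–Na2EDTA buffer (pH about 10.5), 0 °C; extraction with pentane and careful concentration
Reagents that add atoms: potassium peroxymonosulfate (active part of Oxone), [K+].[O-]S(=O)(=O)OO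
Why: In the Shi epoxidation the chiral dioxirane of the D-fructose-derived catalyst meets the only alkene of 9 through the spiro transition state, which for alkenes of the type Me2C=CHR delivers oxygen to the face that gives the R oxirane carbon, while the terminal alkyne is inert.

Step 5
Reactants: 11 3-bromobut-3-en-1-ol; 12 tert-butyl methyl iminodicarboxylate
Product: 13 tert-butyl methyl (3-bromobut-3-en-1-yl)imidodicarbonate
Conditions: PPh3, DIAD, THF, 0 °C to rt
Reagents that add atoms: none
Why: In the Mitsunobu reaction the acidic imide N–H of 12 is alkylated by the activated primary alcohol, which brings in the nitrogen together with the methyl carbamate of the target.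

Step 6
Reactants: 13 tert-butyl methyl (3-bromobut-3-en-1-yl)imidodicarbonate
Product: 14 methyl (3-bromobut-3-en-1-yl)carbamate
Conditions: CF3CO2H, CH2Cl2, 0 °C to rt
Reagents that add atoms: none
Why: Acidolysis (loss of the tert-butyl cation, then decarboxylation) removes only the Boc group, because the methyl carbamate and the bromoalkene are stable to CF3CO2H.

Step 7
Reactants: 10 (3R)-2,2-dimethyl-3-(prop-2-yn-1-yl)oxirane; 14 methyl (3-bromobut-3-en-1-yl)carbamate
Product: 15 methyl {6-[(2R)-3,3-dimethyloxiran-2-yl]-3-methylidenehex-4-yn-1-yl}carbamate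
Conditions: PdCl2(PPh3)2 (3 mol %), CuI (6 mol %), Et3N, THF, rt to 40 °C
Reagents that add atoms: none
Why: The Sonogashira coupling of a terminal alkyne with a 2-bromo-1-alkene forms the 2-substituted 1-en-3-yne under amine-base conditions that leave the oxirane, its stereocentre and the carbamate N–H untouched.

Step 8
Reactants: 6 2-(benzenesulfonyl)-4-[(2E)-hexa-2,5-dien-1-yl]-1,3-thiazole; 15 methyl {6-[(2R)-3,3-dimethyloxiran-2-yl]-3-methylidenehex-4-yn-1-yl}carbamate
Product: 19 methyl [(7R)-8-{4-[(2E)-hexa-2,5-dien-1-yl]-1,3-thiazol-2-yl}-7-hydroxy-8-methyl-3-methylidenenon-4-yn-1-yl]carbamate, via titanoxy tertiary radical 16 (not isolated), via ipso adduct radical 17 (not isolated), via titanium alkoxide 18 (not isolated)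
Conditions: Cp2TiCl2 (20 mol %), Mn dust (2 equiv), 2,4,6-collidine·HCl (2.5 equiv), 6 (2 equiv, excess recovered), THF (0.5 M in 6), rt, 15 added over 6 h; aqueous NaH2PO4 work-up
Reagents that add atoms: none
Why: Proposed new method: Cp2TiCl, formed in the flask from Cp2TiCl2 and Mn, binds the oxirane oxygen of 15 and breaks the O–CMe2 bond homolytically to the β-titanoxy tertiary radical 16, which as a nucleophilic radical adds to the electron-poor C2 of 6 to give 17; β-scission of the C2–S(sulfonyl) bond restores the aromatic thiazole in 18, a second Cp2TiCl reduces the expelled PhSO2 radical to sulfinate, and collidinium chloride protonates both Ti–O bonds, which frees 19 and returns Cp2TiCl2 to the Mn-driven cycle. The closest known reaction types are the reductive epoxide opening with trivalent titanium and intermolecular trapping of the β-titanoxy radical by electron-poor alkenes (Nugent-RajanBabu reaction), the Cp2TiCl2-catalysed intramolecular radical arylation of epoxides, and the homolytic ipso-substitution of 2-sulfonylbenzothiazoles by tertiary alkyl radicals; only their union in one intermolecular event on a monocyclic thiazole is new. No ring is closed: the temporary oxirane is opened and the thiazole ring is kept. No stereocentre is formed: the new quaternary carbon carries two identical methyl groups, and the carbinol C–O bond is never broken, so the R configuration of step 4 should pass into 19 unchanged. The step needs regioselective opening (secured by tertiary over secondary radical stability), attack at C2 instead of C5 (secured by the sulfonyl nucleofuge, by the position between S1 and N3, neither of which carries a substituent that could block a bulky radical, and by the irreversible rearomatisation), and preference for 6 over the enyne and the isolated alkenes (secured by polarity matching, by the excess and high concentration of 6, by slow addition of 15 at low Cp2TiCl concentration, and by the linear alkyne, which leaves only slow 4-exo and 5-endo closures and no 1,5-hydrogen shift).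

Step 9
Reactants: 19 methyl [(7R)-8-{4-[(2E)-hexa-2,5-dien-1-yl]-1,3-thiazol-2-yl}-7-hydroxy-8-methyl-3-methylidenenon-4-yn-1-yl]carbamate
Product: 20 target
Conditions: Zn(Cu/Ag) couple (from Zn dust, Cu(OAc)2 and AgNO3), MeOH–H2O 1:1, 40 °C, argon, dark
Reagents that add atoms: none
Why: The Zn(Cu/Ag) couple (Boland reduction) transfers two hydrogens syn to conjugated alkynes only, so the enyne should become the Z diene while the isolated alkenes, the thiazole, the carbamate and the carbinol stereocentre stay untouched.

## Compound list

1 | pent-1-en-4-yne | C=CCC#C | starting material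
2 | 4-(chloromethyl)-1,3-thiazole | ClCc1cscn1 | starting material
3 | chlorobis(cyclopentadienyl)[(1E)-penta-1,4-dien-1-yl]zirconium | C=CC/C=C/[Zr](Cl)(C1C=CC=C1)C1C=CC=C1 | intermediate
4 | 4-[(2E)-hexa-2,5-dien-1-yl]-1,3-thiazole | C=CC/C=C/Cc1cscn1 | intermediate
5 | {4-[(2E)-hexa-2,5-dien-1-yl]-1,3-thiazol-2-yl}lithium | C=CC/C=C/Cc1csc([Li])n1 | intermediate
6 | 2-(benzenesulfonyl)-4-[(2E)-hexa-2,5-dien-1-yl]-1,3-thiazole | C=CC/C=C/Cc1csc(S(=O)(=O)c2ccccc2)n1 | intermediate
7 | 1-bromo-3-methylbut-2-ene (prenyl bromide) | CC(C)=CCBr | starting material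
8 | ethynylmagnesium bromide | C#C[Mg]Br | starting material
9 | 5-methylhex-4-en-1-yne | CC(C)=CCC#C | intermediate
10 | (3R)-2,2-dimethyl-3-(prop-2-yn-1-yl)oxirane | CC1(C)O[C@@H]1CC#C | intermediate
11 | 3-bromobut-3-en-1-ol | C=C(Br)CCO | starting material
12 | tert-butyl methyl iminodicarboxylate | COC(=O)NC(=O)OC(C)(C)C | starting material
13 | tert-butyl methyl (3-bromobut-3-en-1-yl)imidodicarbonate | C=C(Br)CCN(C(=O)OC)C(=O)OC(C)(C)C | intermediate
14 | methyl (3-bromobut-3-en-1-yl)carbamate | C=C(Br)CCNC(=O)OC | intermediate
15 | methyl {6-[(2R)-3,3-dimethyloxiran-2-yl]-3-methylidenehex-4-yn-1-yl}carbamate | CC1(C)O[C@@H]1CC#CC(=C)CCNC(=O)OC | intermediate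
16 | tertiary carbon radical Me2C(·)–CH(OTiClCp2)–, from opening of the oxirane of 15, R at the titanoxy carbon | C[C](C)[C@H](O[Ti](Cl)(C1C=CC=C1)C1C=CC=C1)CC#CC(=C)CCNC(=O)OC | intermediate
17 | adduct of 16 at C2 of 6: 2,2-disubstituted thiazoline radical, drawn with the spin on N3, C2 configuration undefined | C=CC/C=C/CC1=CSC(S(=O)(=O)c2ccccc2)(C(C)(C)[C@H](O[Ti](Cl)(C2C=CC=C2)C2C=CC=C2)CC#CC(=C)CCNC(=O)OC)[N]1 | intermediate
18 | chlorobis(cyclopentadienyl)titanium alkoxide of 19 | C=CC/C=C/Cc1csc(C(C)(C)[C@H](O[Ti](Cl)(C2C=CC=C2)C2C=CC=C2)CC#CC(=C)CCNC(=O)OC)n1 | intermediate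
19 | methyl [(7R)-8-{4-[(2E)-hexa-2,5-dien-1-yl]-1,3-thiazol-2-yl}-7-hydroxy-8-methyl-3-methylidenenon-4-yn-1-yl]carbamate | C=CC/C=C/Cc1csc(C(C)(C)[C@H](O)CC#CC(=C)CCNC(=O)OC)n1 | intermediate
20 | methyl [(4Z,7R)-8-{4-[(2E)-hexa-2,5-dien-1-yl]-1,3-thiazol-2-yl}-7-hydroxy-8-methyl-3-methylidenenon-4-en-1-yl]carbamate | C=CC/C=C/Cc1csc(C(C)(C)[C@H](O)C/C=C\C(=C)CCNC(=O)OC)n1 | target

## Step count and risks

Total step count: 9.
Longest linear sequence: 5 steps (steps 3, 4, 7, 8 and 9 from 7; the sequence through steps 5, 6, 7, 8 and 9 from 11 is equally long).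

**1. Step 8 (key step, new method).**
- What may go wrong: the tertiary radical may lose a hydrogen atom to trivalent titanium (disproportionation towards an allylic alcohol). It may add to the enyne of a second molecule. The ipso addition may be too slow on a monocyclic thiazole. Chloride may open the oxirane.
- Fallback (known chemistry): it sets out from 6 and comes back to the route at 19. The same C2–CMe2 bond is made by a polar substitution with a small nucleophile, and the side chain is grown afterwards. Nucleophilic aromatic substitution of the sulfonyl group of 6 by the potassium anion of isobutyronitrile (KN(SiMe3)2, toluene, 0 °C to rt) should give 2-{4-[(2E)-hexa-2,5-dien-1-yl]-1,3-thiazol-2-yl}-2-methylpropanenitrile F1. Reduction with i-Bu2AlH (toluene, −78 °C) and mild acidic hydrolysis of the imine should give 2-{4-[(2E)-hexa-2,5-dien-1-yl]-1,3-thiazol-2-yl}-2-methylpropanal F2. Catalytic asymmetric propargylation follows, with allenylboronic acid pinacol ester and a chiral BINOL-derived phosphoric acid, using the antipode that attacks the face leading to the R carbinol. It should give (3R)-2-{4-[(2E)-hexa-2,5-dien-1-yl]-1,3-thiazol-2-yl}-2-methylhex-5-yn-3-ol F3. Sonogashira coupling of F3 with 14 under the conditions of step 7 gives 19.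

**2. Step 9.**
- What may go wrong: incomplete conversion through passivation of the metal surface by the thiazole, over-reduction of the diene, or erosion of the Z geometry.
- Fallback: it sets out from 19 and comes back at 20. It uses the carbinol as a handle for a tethered syn hydrometalation in place of a surface reduction. Silylation with 1,1,3,3-tetramethyldisilazane (THF, rt to 50 °C) should give methyl [(7R)-7-[(dimethylsilyl)oxy]-8-{4-[(2E)-hexa-2,5-dien-1-yl]-1,3-thiazol-2-yl}-8-methyl-3-methylidenenon-4-yn-1-yl]carbamate F4. Pt2[(CH2=CHSiMe2)2O]3 (cat, THF, rt) should then trigger the intramolecular 5-exo syn hydrosilylation of the alkyne. The product is methyl (4-{(3E,5R)-5-[2-{4-[(2E)-hexa-2,5-dien-1-yl]-1,3-thiazol-2-yl}propan-2-yl]-2,2-dimethyl-1,2-oxasilolan-3-ylidene}-3-methylidenebutyl)carbamate F5. Bu4NF in THF removes silicon from carbon with retention and from oxygen, which gives 20 with the Z alkene.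

**3. Step 1.**
- What may go wrong: migration of the skipped double bonds into conjugation under the action of metal hydride species, competing hydrozirconation of the terminal alkene, or self-quaternisation of the free base of 2 before it couples.
- Fallback: it sets out from 3 and 2 and comes back at 4, with the polarity of the two partners exchanged. Quenching of 3 with I2 (THF, 0 °C) should give (1E)-1-iodopenta-1,4-diene F6, which is purified free of zirconium. Insertion of Zn dust into 2 in the presence of LiCl (THF, rt) should give chloro(1,3-thiazol-4-ylmethyl)zinc F7. Negishi coupling of F7 with F6 (Pd(PPh3)4, THF, rt) proceeds with retention of the alkene geometry and gives 4.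

## Further compounds

F1 | step 8 | 2-{4-[(2E)-hexa-2,5-dien-1-yl]-1,3-thiazol-2-yl}-2-methylpropanenitrile | C=CC/C=C/Cc1csc(C(C)(C)C#N)n1
F2 | step 8 | 2-{4-[(2E)-hexa-2,5-dien-1-yl]-1,3-thiazol-2-yl}-2-methylpropanal | C=CC/C=C/Cc1csc(C(C)(C)C=O)n1
F3 | step 8 | (3R)-2-{4-[(2E)-hexa-2,5-dien-1-yl]-1,3-thiazol-2-yl}-2-methylhex-5-yn-3-ol | C=CC/C=C/Cc1csc(C(C)(C)[C@H](O)CC#C)n1
F4 | step 9 | methyl [(7R)-7-[(dimethylsilyl)oxy]-8-{4-[(2E)-hexa-2,5-dien-1-yl]-1,3-thiazol-2-yl}-8-methyl-3-methylidenenon-4-yn-1-yl]carbamate | C=CC/C=C/Cc1csc(C(C)(C)[C@H](O[SiH](C)C)CC#CC(=C)CCNC(=O)OC)n1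
F5 | step 9 | methyl (4-{(3E,5R)-5-[2-{4-[(2E)-hexa-2,5-dien-1-yl]-1,3-thiazol-2-yl}propan-2-yl]-2,2-dimethyl-1,2-oxasilolan-3-ylidene}-3-methylidenebutyl)carbamate | C=CC/C=C/Cc1csc(C(C)(C)[C@H]2C/C(=C\C(=C)CCNC(=O)OC)[Si](C)(C)O2)n1
F6 | step 1 | (1E)-1-iodopenta-1,4-diene | C=CC/C=C/I
F7 | step 1 | chloro(1,3-thiazol-4-ylmethyl)zinc | Cl[Zn]Cc1cscn1
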